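Atoms carry labdane numbers: ring A = C1–C5 and C10, ring B = C5–C10, C17 = CH3 on C8, C18 = CH2O and C19 = CH3 on C4, C20 = CH3 on C10, C11–C16 = side chain.
Cuts, in retrosynthetic order: the two ester C–O bonds (C15 malonate, C18 angelate); ring B at C9–C10 together with C8–O; C10=C20; C4–C18 and C5–C6 on a ring-A cyclohexenone; the chain at C6–C7.
Enabling feature: C10 and C8 are fully substituted carbons flanking C9, and C7, C8, C17, C9 and C11–C16 are the skeleton of (S)-citronellol, so ring B can close when an (E)-C8=C9 alkene hung from C5 attacks a C10 cation and oxygen arrives at C8.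
Forward order: citronellol becomes a C6–C16 Grignard reagent; it joins the purchased ring A at C5 and formaldehyde is taken up at C4; C3 is deoxygenated; C10 is unveiled and methylenated; ring B closes; the esters are set last.
Stereochemistry: C13 from (S)-citronellol; C5 from a chiral copper catalyst; C4 from hydroxymethylation anti to the C5 chain; C10, C9 and C8 from chair-like anti addition across the E alkene; the Z ester from angelic acid.

Key step: step 14

Remark: enone 9 is taken as purchased; it is otherwise one dehydrogenation away from the saturated ketal.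
Remark: the copper–carbene catalyst is assumed to select faces on enone 11 as it does on 2-methylcyclohex-2-enone; the ligand antipode is chosen to give 6R in 14.

Step 1
Reactants: 1 (S)-citronellol
Product: 2 citronellol tert-butyldiphenylsilyl ether
Conditions: TBDPSCl, imidazole, DMF, 0 °C → rt
Reagents that add atoms: tert-butyl(chloro)diphenylsilane, CC(C)(C)[Si](Cl)(c1ccccc1)c1ccccc1
Why: Imidazole-promoted silylation of the only hydroxyl gives an ether that should survive organomagnesium chemistry, hydride and the acid of step 14 and leave with fluoride at the end.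

Step 2
Reactants: 2 citronellol tert-butyldiphenylsilyl ether
Product: 4 (2E,6S)-8-silyloxy-2,6-dimethyloct-2-enal, via allylic alcohol 3 (not isolated)
Conditions: SeO2 (0.3 equiv), t-BuOOH, CH2Cl2, rt; crude product, MnO2, CH2Cl2, rt
Reagents that add atoms: tert-butyl hydroperoxide, CC(C)(C)OO (oxygen relayed by SeO2)
Why: Riley-type allylic oxidation (ene reaction, then [2,3] shift) attacks the E methyl of the prenyl terminus, which fixes the later C8=C9 geometry, and MnO2 converges alcohol 3 and any enal already formed to the single enal.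

Step 3
Reactants: 4 (2E,6S)-8-silyloxy-2,6-dimethyloct-2-enal
Product: 5 (3S,6E)-3,7-dimethylnona-6,8-dienyl silyl ether
Conditions: Ph3PCH3Br, KOt-Bu, THF, 0 °C → rt
Reagents that add atoms: methyltriphenylphosphonium bromide, C[P+](c1ccccc1)(c1ccccc1)c1ccccc1.[Br-]
Why: Wittig methylenation of the enal adds C6 and leaves the trisubstituted alkene geometry untouched.

Step 4
Reactants: 5 (3S,6E)-3,7-dimethylnona-6,8-dienyl silyl ether
Product: 7 (3E,7S)-9-silyloxy-3,7-dimethylnon-3-en-1-ol, via alkylborane 6 (not isolated)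
Conditions: 9-BBN-H, THF, 0 °C → rt; then NaOH, H2O2, 0 °C
Reagents that add atoms: hydrogen peroxide, OO
Why: Hydroboration–oxidation with a bulky borane is selective for the terminal vinyl group of such a diene (anti-Markovnikov), as in the classical route to homogeraniol, and makes C6 a primary alcohol.

Step 5
Reactants: 7 (3E,7S)-9-silyloxy-3,7-dimethylnon-3-en-1-ol
Product: 8 (3S,6E)-9-bromo-3,7-dimethylnon-6-enyl silyl ether
Conditions: CBr4, PPh3, CH2Cl2, 0 °C
Reagents that add atoms: carbon tetrabromide, BrC(Br)(Br)Br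
Why: The Appel reaction displaces the primary homoallylic alcohol by SN2 without allylic transposition.

Step 6
Reactants: 9 1,4-dioxaspiro[4.5]dec-6-en-8-one
Product: 10 7-iodo-1,4-dioxaspiro[4.5]dec-6-en-8-one
Conditions: I2, pyridine, CH2Cl2, 0 °C → rt
Reagents that add atoms: iodine, [I][I]
Why: Pyridine-mediated α-iodination of a cyclic enone (conjugate addition, iodination, elimination) is routine for this ketal enone.

Step 7
Reactants: 10 7-iodo-1,4-dioxaspiro[4.5]dec-6-en-8-one
Product: 11 7-methyl-1,4-dioxaspiro[4.5]dec-6-en-8-one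
Conditions: MeB(OH)2, Pd(OAc)2 (5 mol %), SPhos (10 mol %), K3PO4, toluene/H2O, 80 °C
Reagents that add atoms: methylboronic acid, CB(O)O
Why: Suzuki–Miyaura coupling of the α-iodoenone installs the future C19 methyl under basic conditions that the ketal tolerates.

Step 8
Reactants: 8 (3S,6E)-9-bromo-3,7-dimethylnon-6-enyl silyl ether; 11 7-methyl-1,4-dioxaspiro[4.5]dec-6-en-8-one
Product: 14 (6R,7S)-6-alkyl-7-(hydroxymethyl)-7-methyl-1,4-dioxaspiro[4.5]decan-8-one, via Grignard reagent 12 (not isolated), via magnesium enolate 13 (not isolated)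
Conditions: 8, Mg, Et2O, rt; then 11, Cu(OTf)2 (3 mol %), leucinol-derived N-mesityl hydroxyalkyl imidazolinium hexafluorophosphate (4 mol %), Et2O, −30 °C; then CH2O (gas), THF, −78 → −40 °C; aq. NH4Cl
Reagents that add atoms: formaldehyde, C=O
Why: Copper–carbene-catalysed asymmetric conjugate addition of a Grignard reagent to an α-methyl cyclic enone should set C5 by catalyst control, and the aldol reaction of enolate 13 with formaldehyde should occur anti to the new C5 chain, making C4 quaternary with CH2OH trans to the chain.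

Step 9
Reactants: 14 (6R,7S)-6-alkyl-7-(hydroxymethyl)-7-methyl-1,4-dioxaspiro[4.5]decan-8-one
Product: 15 C18 pivalate of 14
Conditions: PivCl, pyridine, DMAP (cat.), CH2Cl2, 0 °C → rt
Reagents that add atoms: pivaloyl chloride, CC(C)(C)C(Cl)=O
Why: Pyridine/DMAP acylation of the neopentyl primary alcohol blocks retro-aldol loss of formaldehyde and gives an ester that should neither trap a cation nor be cleaved in step 14.

Step 10
Reactants: 15 C18 pivalate of 14
Product: 16 C3 tosylhydrazone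
Conditions: TsNHNH2, MeOH/THF, 4 Å molecular sieves, 55 °C
Reagents that add atoms: 4-methylbenzenesulfonohydrazide, Cc1ccc(cc1)S(=O)(=O)NN
Why: Hydrazone condensation can occur only at the C3 ketone because C10 is masked as the dioxolane.

Step 11
Reactants: 16 C3 tosylhydrazone
Product: 18 C3-deoxygenated ketal pivalate, via N-borylhydrazide 17 (not isolated)
Conditions: catecholborane, CHCl3, 0 °C → rt; then NaOAc·3H2O, reflux
Reagents that add atoms: none
Why: Caglioti-type reduction with catecholborane (hydroboration of C=N, then acetate-induced loss of sulfinate and dinitrogen from the diazene) turns C3 into CH2 without reagents that would harm the ester, the ketal or the alkene.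

Step 12
Reactants: 18 C3-deoxygenated ketal pivalate
Product: 19 (1S,2R)-configured C10 ketone
Conditions: PPTS, acetone/H2O (10:1), 55 °C
Reagents that add atoms: water, O
Why: Weak-acid ketal hydrolysis frees the C10 carbonyl, the mild acid being chosen so that C5, now α to a ketone, is not enolised.

Step 13
Reactants: 19 (1S,2R)-configured C10 ketone
Product: 20 ring-A diene with C10 methylidene
Conditions: Zn, CH2Br2, TiCl4, THF (reagent pre-formed at −40 → 5 °C); then 19, CH2Cl2, 0 °C → rt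
Reagents that add atoms: dibromomethane, BrCBr
Why: Takai–Lombardo methylenation is non-basic, so the hindered and epimerisable ketone should give the methylidene without change at C5 or attack on the ester.

Step 14
Reactants: 20 ring-A diene with C10 methylidene
Product: 22 bicyclic C8 tertiary alcohol, via C8 trifluoroacetate 21 (not isolated)
Conditions: CF3CO2H (20 equiv), CH2Cl2, −40 → −10 °C; then K2CO3, MeOH, 0 °C
Reagents that add atoms: trifluoroacetic acid, OC(=O)C(F)(F)F (supplies the C8 oxygen; its acyl group leaves in the work-up)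
Why: CF3CO2H protonates the 1,1-disubstituted C10=C20 alkene to the tertiary C10 cation, the (E)-C8=C9 alkene attacks it through C9, and the tertiary C8 cation is captured by trifluoroacetate to give 21, whose methanolysis unveils the alcohol, a net Markovnikov cyclisation–hydration. The closest known chemistry is the proton-initiated cation–olefin cyclisation of monocyclic homofarnesyl-type alcohols and acids to trans-fused bicycles, combined with the usual trapping of a terminal tertiary cation by a carboxylic acid solvent. Ring B (C5–C10) closes in a 6-endo-trig mode through a chair-like transition state. At C10, C9 arrives equatorially on the ring-A chair, so C20 becomes axial and the fusion trans, which the pre-set C5 centre with its equatorial chain dictates; at C9 the E geometry within the chair puts C11 equatorial and H-9 axial, anti to C20; at C8 the nucleophile enters antiperiplanar to the new C9–C10 bond, that is equatorially, and leaves C17 axial. The step needs initiation at the methylidene, ring closure faster than loss of H-5 from the C10 cation, and capture faster than proton loss from the C8 cation; low temperature, excess nucleophilic acid, two tertiary cation sites, the fixed E alkene and the non-participating pivalate and silyl ether should secure this.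

Step 15
Reactants: 22 bicyclic C8 tertiary alcohol
Product: 23 C8,C18 diol
Conditions: i-Bu2AlH (3.5 equiv), CH2Cl2, −78 → 0 °C; aq. KNaC4H4O6
Reagents that add atoms: none
Why: Hydride cleavage of the hindered pivalate is standard and spares the silyl ether and the tertiary alcohol.

Step 16
Reactants: 23 C8,C18 diol; 24 angelic acid
Product: 26 C18 angelate, via mixed anhydride 25 (not isolated)
Conditions: 24, 2,4,6-trichlorobenzoyl chloride, Et3N, toluene, rt; then 23, 75 °C
Reagents that add atoms: none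
Why: Yamaguchi-type esterification through the trichlorobenzoyl mixed anhydride without DMAP is the established way to make angelates without Z to E isomerisation, and only the primary C18 hydroxyl should be acylated, not the tertiary C8 hydroxyl.

Step 17
Reactants: 26 C18 angelate
Product: 27 C15 alcohol
Conditions: HF·pyridine, pyridine/THF, 0 °C → rt
Reagents that add atoms: none
Why: Buffered fluoride desilylation removes the silyl ether without acyl migration or isomerisation of the angelate.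

Step 18
Reactants: 27 C15 alcohol; 28 Meldrum's acid
Product: 29 CNP0286290.1
Conditions: 28 (1.3 equiv), toluene, 95 °C
Reagents that add atoms: none
Why: Thermal alcoholysis of Meldrum's acid by a primary alcohol gives the malonic half ester directly with loss of acetone, while the tertiary C8 alcohol is too hindered to react.

Compound list
1 | (3S)-3,7-dimethyloct-6-en-1-ol, (S)-citronellol | CC(C)=CCC[C@H](C)CCO | starting material
2 | tert-butyl{[(3S)-3,7-dimethyloct-6-en-1-yl]oxy}diphenylsilane | CC(C)=CCC[C@H](C)CCO[Si](c1ccccc1)(c1ccccc1)C(C)(C)C | intermediate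
3 | (2E,6S)-8-{[tert-butyl(diphenyl)silyl]oxy}-2,6-dimethyloct-2-en-1-ol | OC/C(C)=C/CC[C@H](C)CCO[Si](c1ccccc1)(c1ccccc1)C(C)(C)C | intermediate
4 | (2E,6S)-8-{[tert-butyl(diphenyl)silyl]oxy}-2,6-dimethyloct-2-enal | O=C/C(C)=C/CC[C@H](C)CCO[Si](c1ccccc1)(c1ccccc1)C(C)(C)C | intermediate
5 | tert-butyl{[(3S,6E)-3,7-dimethylnona-6,8-dien-1-yl]oxy}diphenylsilane | C=C/C(C)=C/CC[C@H](C)CCO[Si](c1ccccc1)(c1ccccc1)C(C)(C)C | intermediate
6 | 9-[(3E,7S)-9-{[tert-butyl(diphenyl)silyl]oxy}-3,7-dimethylnon-3-en-1-yl]-9-borabicyclo[3.3.1]nonane | C1CCC2CCCC1B2CC/C(C)=C/CC[C@H](C)CCO[Si](c1ccccc1)(c1ccccc1)C(C)(C)C | intermediate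
7 | (3E,7S)-9-{[tert-butyl(diphenyl)silyl]oxy}-3,7-dimethylnon-3-en-1-ol | OCC/C(C)=C/CC[C@H](C)CCO[Si](c1ccccc1)(c1ccccc1)C(C)(C)C | intermediate
8 | {[(3S,6E)-9-bromo-3,7-dimethylnon-6-en-1-yl]oxy}(tert-butyl)diphenylsilane | BrCC/C(C)=C/CC[C@H](C)CCO[Si](c1ccccc1)(c1ccccc1)C(C)(C)C | intermediate
9 | 1,4-dioxaspiro[4.5]dec-6-en-8-one | O=C1C=CC2(CC1)OCCO2 | starting material
10 | 7-iodo-1,4-dioxaspiro[4.5]dec-6-en-8-one | O=C1C(I)=CC2(CC1)OCCO2 | intermediate
11 | 7-methyl-1,4-dioxaspiro[4.5]dec-6-en-8-one | CC1=CC2(CCC1=O)OCCO2 | intermediate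
12 | [(3E,7S)-9-{[tert-butyl(diphenyl)silyl]oxy}-3,7-dimethylnon-3-en-1-yl]magnesium bromide | Br[Mg]CC/C(C)=C/CC[C@H](C)CCO[Si](c1ccccc1)(c1ccccc1)C(C)(C)C | intermediate
13 | bromomagnesium (6R)-6-[(3E,7S)-9-{[tert-butyl(diphenyl)silyl]oxy}-3,7-dimethylnon-3-en-1-yl]-7-methyl-1,4-dioxaspiro[4.5]dec-7-en-8-olate | CC1=C(O[Mg]Br)CCC2(OCCO2)[C@@H]1CC/C(C)=C/CC[C@H](C)CCO[Si](c1ccccc1)(c1ccccc1)C(C)(C)C | intermediate
14 | (6R,7S)-6-[(3E,7S)-9-{[tert-butyl(diphenyl)silyl]oxy}-3,7-dimethylnon-3-en-1-yl]-7-(hydroxymethyl)-7-methyl-1,4-dioxaspiro[4.5]decan-8-one | OC[C@@]1(C)C(=O)CCC2(OCCO2)[C@@H]1CC/C(C)=C/CC[C@H](C)CCO[Si](c1ccccc1)(c1ccccc1)C(C)(C)C | intermediate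
15 | [(6R,7S)-6-[(3E,7S)-9-{[tert-butyl(diphenyl)silyl]oxy}-3,7-dimethylnon-3-en-1-yl]-7-methyl-8-oxo-1,4-dioxaspiro[4.5]decan-7-yl]methyl 2,2-dimethylpropanoate | CC(C)(C)C(=O)OC[C@@]1(C)C(=O)CCC2(OCCO2)[C@@H]1CC/C(C)=C/CC[C@H](C)CCO[Si](c1ccccc1)(c1ccccc1)C(C)(C)C | intermediate
16 | [(6R,7R)-6-[(3E,7S)-9-{[tert-butyl(diphenyl)silyl]oxy}-3,7-dimethylnon-3-en-1-yl]-7-methyl-8-{2-[(4-methylphenyl)sulfonyl]hydrazinylidene}-1,4-dioxaspiro[4.5]decan-7-yl]methyl 2,2-dimethylpropanoate | CC(C)(C)C(=O)OC[C@@]1(C)C(=NNS(=O)(=O)c2ccc(C)cc2)CCC2(OCCO2)[C@@H]1CC/C(C)=C/CC[C@H](C)CCO[Si](c1ccccc1)(c1ccccc1)C(C)(C)C | intermediate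
17 | N-(1,3,2-benzodioxaborol-2-yl)-N′-tosylhydrazine adduct of 16 at ring carbon 8 (configuration at that carbon undefined and lost in the same flask) | CC(C)(C)C(=O)OC[C@@]1(C)C(N(B2Oc3ccccc3O2)NS(=O)(=O)c2ccc(C)cc2)CCC2(OCCO2)[C@@H]1CC/C(C)=C/CC[C@H](C)CCO[Si](c1ccccc1)(c1ccccc1)C(C)(C)C | intermediate
18 | [(6R,7S)-6-[(3E,7S)-9-{[tert-butyl(diphenyl)silyl]oxy}-3,7-dimethylnon-3-en-1-yl]-7-methyl-1,4-dioxaspiro[4.5]decan-7-yl]methyl 2,2-dimethylpropanoate | CC(C)(C)C(=O)OC[C@@]1(C)CCCC2(OCCO2)[C@@H]1CC/C(C)=C/CC[C@H](C)CCO[Si](c1ccccc1)(c1ccccc1)C(C)(C)C | intermediate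
19 | [(1S,2R)-2-[(3E,7S)-9-{[tert-butyl(diphenyl)silyl]oxy}-3,7-dimethylnon-3-en-1-yl]-1-methyl-3-oxocyclohexyl]methyl 2,2-dimethylpropanoate | CC(C)(C)C(=O)OC[C@@]1(C)CCCC(=O)[C@@H]1CC/C(C)=C/CC[C@H](C)CCO[Si](c1ccccc1)(c1ccccc1)C(C)(C)C | intermediate
20 | [(1S,2S)-2-[(3E,7S)-9-{[tert-butyl(diphenyl)silyl]oxy}-3,7-dimethylnon-3-en-1-yl]-1-methyl-3-methylidenecyclohexyl]methyl 2,2-dimethylpropanoate | CC(C)(C)C(=O)OC[C@@]1(C)CCCC(=C)[C@@H]1CC/C(C)=C/CC[C@H](C)CCO[Si](c1ccccc1)(c1ccccc1)C(C)(C)C | intermediate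
21 | [(1S,4aR,5S,6S,8aS)-5-[(3S)-5-{[tert-butyl(diphenyl)silyl]oxy}-3-methylpentyl]-1,4a,6-trimethyl-6-(trifluoroacetoxy)decahydronaphthalen-1-yl]methyl 2,2-dimethylpropanoate | CC(C)(C)C(=O)OC[C@@]1(C)CCC[C@]2(C)[C@@H]1CC[C@](C)(OC(=O)C(F)(F)F)[C@H]2CC[C@H](C)CCO[Si](c1ccccc1)(c1ccccc1)C(C)(C)C | intermediate
22 | [(1S,4aR,5S,6S,8aS)-5-[(3S)-5-{[tert-butyl(diphenyl)silyl]oxy}-3-methylpentyl]-6-hydroxy-1,4a,6-trimethyldecahydronaphthalen-1-yl]methyl 2,2-dimethylpropanoate | CC(C)(C)C(=O)OC[C@@]1(C)CCC[C@]2(C)[C@@H]1CC[C@](C)(O)[C@H]2CC[C@H](C)CCO[Si](c1ccccc1)(c1ccccc1)C(C)(C)C | intermediate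
23 | (1S,2S,4aS,5S,8aR)-1-[(3S)-5-{[tert-butyl(diphenyl)silyl]oxy}-3-methylpentyl]-5-(hydroxymethyl)-2,5,8a-trimethyldecahydronaphthalen-2-ol | OC[C@@]1(C)CCC[C@]2(C)[C@@H]1CC[C@](C)(O)[C@H]2CC[C@H](C)CCO[Si](c1ccccc1)(c1ccccc1)C(C)(C)C | intermediate
24 | (2Z)-2-methylbut-2-enoic acid, angelic acid | C/C=C(/C)C(=O)O | starting material
25 | (2Z)-2-methylbut-2-enoic 2,4,6-trichlorobenzoic anhydride | C/C=C(/C)C(=O)OC(=O)c1c(Cl)cc(Cl)cc1Cl | intermediate
26 | [(1S,4aR,5S,6S,8aS)-5-[(3S)-5-{[tert-butyl(diphenyl)silyl]oxy}-3-methylpentyl]-6-hydroxy-1,4a,6-trimethyldecahydronaphthalen-1-yl]methyl (2Z)-2-methylbut-2-enoate | C/C=C(/C)C(=O)OC[C@@]1(C)CCC[C@]2(C)[C@@H]1CC[C@](C)(O)[C@H]2CC[C@H](C)CCO[Si](c1ccccc1)(c1ccccc1)C(C)(C)C | intermediate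
27 | [(1S,4aR,5S,6S,8aS)-6-hydroxy-5-[(3S)-5-hydroxy-3-methylpentyl]-1,4a,6-trimethyldecahydronaphthalen-1-yl]methyl (2Z)-2-methylbut-2-enoate | C/C=C(/C)C(=O)OC[C@@]1(C)CCC[C@]2(C)[C@@H]1CC[C@](C)(O)[C@H]2CC[C@H](C)CCO | intermediate
28 | 2,2-dimethyl-1,3-dioxane-4,6-dione, Meldrum's acid | CC1(C)OC(=O)CC(=O)O1 | starting material
29 | 3-{[(3S)-5-[(1S,2S,4aS,5S,8aR)-2-hydroxy-2,5,8a-trimethyl-5-({[(2Z)-2-methylbut-2-enoyl]oxy}methyl)decahydronaphthalen-1-yl]-3-methylpentyl]oxy}-3-oxopropanoic acid, CNP0286290.1 | C/C=C(/C)C(=O)OC[C@@]1(C)CCC[C@]2(C)[C@@H]1CC[C@](C)(O)[C@H]2CC[C@H](C)CCOC(=O)CC(=O)O | target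

Total step count: 18. Longest linear sequence: 16 steps (steps 1–5 and 8–18); steps 6 and 7 form the short ring-A branch.

Steps most likely to fail

1. Step 14. The C8 cation may lose a proton faster than it is captured, the chain alkene may be protonated before the methylidene, or H-5 may be lost from the C10 cation and erode the C5 centre. The fallback sets out from 20 and addresses the first of these. Ring B would be closed with a non-nucleophilic strong acid (ClSO3H, 2-nitropropane, −78 °C, Et3N quench), aiming at the bicyclic alkenes, written as the exocyclic C8=C17 alkene F1 (its ring-B trisubstituted isomer behaves alike). These would then be hydrated by Mukaiyama hydration (Co(acac)2, PhSiH3, O2, then PPh3), in which the tertiary C8 radical should take up oxygen from the equatorial face. The sequence comes back to the route at 22.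

2. Step 8. Addition to the α-methyl, γ,γ-dialkoxy enone may be slow or poorly face-selective, so that C5 is formed with low enantiocontrol or 1,2-addition intrudes. The fallback sets out from 8 and 9. Grignard reagent 12 would be added to the unmethylated enone 9 under CuCl/Taniaphos catalysis in Et2O, the best-documented substrate class for this reaction, to give the magnesium enolate F2. Methylation in the same flask (MeI, DMPU) should give the trans methyl ketone F3. Its more substituted enol ether, the trimethylsilyl enol ether F4 (TMSCl, NaI, Et3N, MeCN), would then undergo Mukaiyama aldol hydroxymethylation (aqueous CH2O, Yb(OTf)3, THF) anti to the chain. This comes back to the route at 14.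

3. Step 10. The C3 carbonyl, flanked by the quaternary C4, may condense too slowly, and forcing acid would start to exchange the ketal. The fallback sets out from 15. NaBH4 in MeOH would give the C3 alcohol F5 (either epimer serves). 1,1′-Thiocarbonyldiimidazole with DMAP in toluene at 90 °C, neutral conditions that avoid pivaloyl migration, would give the thiocarbonylimidazolide F6. Barton–McCombie reduction (Bu3SnH, AIBN, toluene, 110 °C) then comes back to the route at 18, bypassing 16 and 17.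

Further compounds
F1 | step 14 | [(1S,4aS,5R,8aS)-5-[(3S)-5-{[tert-butyl(diphenyl)silyl]oxy}-3-methylpentyl]-1,4a-dimethyl-6-methylidenedecahydronaphthalen-1-yl]methyl 2,2-dimethylpropanoate | CC(C)(C)C(=O)OC[C@@]1(C)CCC[C@]2(C)[C@@H]1CCC(=C)[C@H]2CC[C@H](C)CCO[Si](c1ccccc1)(c1ccccc1)C(C)(C)C
F2 | step 8 | bromomagnesium (6R)-6-[(3E,7S)-9-{[tert-butyl(diphenyl)silyl]oxy}-3,7-dimethylnon-3-en-1-yl]-1,4-dioxaspiro[4.5]dec-7-en-8-olate | Br[Mg]OC1=C[C@@H](CC/C(C)=C/CC[C@H](C)CCO[Si](c2ccccc2)(c2ccccc2)C(C)(C)C)C2(CC1)OCCO2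
F3 | step 8 | (6R,7R)-6-[(3E,7S)-9-{[tert-butyl(diphenyl)silyl]oxy}-3,7-dimethylnon-3-en-1-yl]-7-methyl-1,4-dioxaspiro[4.5]decan-8-one | C[C@H]1C(=O)CCC2(OCCO2)[C@@H]1CC/C(C)=C/CC[C@H](C)CCO[Si](c1ccccc1)(c1ccccc1)C(C)(C)C
F4 | step 8 | {[(6R)-6-[(3E,7S)-9-{[tert-butyl(diphenyl)silyl]oxy}-3,7-dimethylnon-3-en-1-yl]-7-methyl-1,4-dioxaspiro[4.5]dec-7-en-8-yl]oxy}trimethylsilane | CC1=C(O[Si](C)(C)C)CCC2(OCCO2)[C@@H]1CC/C(C)=C/CC[C@H](C)CCO[Si](c1ccccc1)(c1ccccc1)C(C)(C)C
F5 | step 10 | [(6R,7S,8R)-6-[(3E,7S)-9-{[tert-butyl(diphenyl)silyl]oxy}-3,7-dimethylnon-3-en-1-yl]-8-hydroxy-7-methyl-1,4-dioxaspiro[4.5]decan-7-yl]methyl 2,2-dimethylpropanoate | CC(C)(C)C(=O)OC[C@@]1(C)[C@H](O)CCC2(OCCO2)[C@@H]1CC/C(C)=C/CC[C@H](C)CCO[Si](c1ccccc1)(c1ccccc1)C(C)(C)C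
F6 | step 10 | [(6R,7S,8R)-6-[(3E,7S)-9-{[tert-butyl(diphenyl)silyl]oxy}-3,7-dimethylnon-3-en-1-yl]-8-[(1H-imidazol-1-ylcarbonothioyl)oxy]-7-methyl-1,4-dioxaspiro[4.5]decan-7-yl]methyl 2,2-dimethylpropanoate | CC(C)(C)C(=O)OC[C@@]1(C)[C@H](OC(=S)n2ccnc2)CCC2(OCCO2)[C@@H]1CC/C(C)=C/CC[C@H](C)CCO[Si](c1ccccc1)(c1ccccc1)C(C)(C)C
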